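**Plan**

1. Locants follow the indene skeleton: C1 (CHMe), C2 (C=O), C3 (CHEt), C3a, C4 (C(Et)CO2H), C5 (C(Et)styryl), C6=C7(Et), C7a. Cyclohexene ring A (C3a–C4–C5–C6=C7–C7a) is fused along C3a–C7a to cyclopentanone ring B (C1–C2–C3–C3a–C7a). This is a Diels–Alder retron in which the three-atom chain C1–C2–C3 ties the diene terminus C7a to the dienophile carbon C3a.
2. Retrosynthesis: C3a–C7a and C4–C5 are cut in one intramolecular Diels–Alder event, giving an open-chain all-(E) styryl-triene/enoate. Its four C=C bonds (styryl CH=CH, C5=C6, C7=C7a, C3a=C4) are then cut by olefinations, and C2–C3 by an aldol.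
3. Forward: the (R)-Roche ester supplies C1/C7a, the aldol joins C2–C3, the dienophile arm is built, then the triene arm. Rings A and B then close together, ring B through the C3a–C7a bond; fluoride deprotection and C2 oxidation finish.
4. Stereochemistry: C1 comes from the chiral pool; C3 and the temporary C2 carbinol from an Evans syn-aldol; alkene geometries from stabilised ylides and a phosphonate. C3a, C4, C5 and C7a arise in the cycloaddition (ester-endo, allylic 1,3-strain control by C1 and C3).
5. Helpers: C2 is carried as a TBS-protected carbinol, because a C2 ketone would let C1 and C3 epimerise. The acid is carried as a 2-(trimethylsilyl)ethyl ester, so the hindered carboxyl is freed by fluoride and not by hydrolysis.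

Key step: step 15

Assumption: the open-chain tetraenoate survives isolation below room temperature (if not, its formation and the cycloaddition merge into one operation); the configuration of the temporary C2 carbinol is immaterial because C2 is oxidised at the end.

**Route**

Step 1
Reactants: 1 methyl (R)-3-hydroxy-2-methylpropanoate
Product: 2 methyl (R)-3-[(tert-butyldimethylsilyl)oxy]-2-methylpropanoate
Conditions: TBSCl, imidazole, CH2Cl2, 0 °C → rt
Reagents that add atoms: tert-butyldimethylsilyl chloride (TBSCl), CC(C)(C)[Si](C)(C)Cl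
Why: Imidazole-promoted silylation of a primary alcohol (silyl ether formation); the stereocentre is not involved.

Step 2
Reactants: 2 methyl (R)-3-[(tert-butyldimethylsilyl)oxy]-2-methylpropanoate
Product: 3 (R)-3-[(tert-butyldimethylsilyl)oxy]-2-methylpropanal
Conditions: i-Bu2AlH (1.1 equiv), CH2Cl2, −78 °C; aq. KNaC4H4O6 work-up; used crude at once
Reagents that add atoms: none
Why: Partial ester reduction by DIBAL-H through a tetrahedral aluminium hemiacetal that is stable at −78 °C and releases the aldehyde only on work-up; the α-stereocentre should be retained if the aldehyde is neither stored nor chromatographed.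

Step 3
Reactants: 4 (S)-4-benzyl-1,3-oxazolidin-2-one; 5 butanoyl chloride
Product: 7 (S)-4-benzyl-3-butanoyl-1,3-oxazolidin-2-one, via lithium oxazolidinide 6 (not isolated)
Conditions: n-BuLi, THF, −78 °C; then 5, −78 → 0 °C
Reagents that add atoms: none
Why: N-Acylation of the lithiated oxazolidinone by the acid chloride (standard loading of an Evans auxiliary); no stereocentre is formed.

Step 4
Reactants: 7 (S)-4-benzyl-3-butanoyl-1,3-oxazolidin-2-one; 3 (R)-3-[(tert-butyldimethylsilyl)oxy]-2-methylpropanal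
Product: 9 (S)-4-benzyl-3-[(2S,3R,4R)-5-[(tert-butyldimethylsilyl)oxy]-2-ethyl-3-hydroxy-4-methylpentanoyl]-1,3-oxazolidin-2-one, via dibutylboron (Z)-enolate 8 (not isolated)
Conditions: n-Bu2BOTf, Et3N, CH2Cl2, −78 → 0 °C; then 3, −78 → 0 °C; pH 7 buffer, MeOH, 30% aq. H2O2, 0 °C
Reagents that add atoms: none
Why: Evans syn-aldol through a closed Zimmerman–Traxler chair in which the benzyl group of the auxiliary shields one face of the (Z)-enolate, which should set the ethyl-bearing carbon (later C3) and the carbinol (later C2) syn, (2S,3R) in the acyl chain; the methyl-bearing centre (later C1) comes from 3, and the 3,4-anti (anti-Felkin) sense is the one a (Z)-enolate prefers, so auxiliary and substrate control are matched.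

Step 5
Reactants: 9 (S)-4-benzyl-3-[(2S,3R,4R)-5-[(tert-butyldimethylsilyl)oxy]-2-ethyl-3-hydroxy-4-methylpentanoyl]-1,3-oxazolidin-2-one
Product: 10 (S)-4-benzyl-3-[(2S,3R,4R)-3,5-bis[(tert-butyldimethylsilyl)oxy]-2-ethyl-4-methylpentanoyl]-1,3-oxazolidin-2-one
Conditions: TBSOTf, 2,6-lutidine, CH2Cl2, −78 → 0 °C
Reagents that add atoms: tert-butyldimethylsilyl trifluoromethanesulfonate (TBSOTf), CC(C)(C)[Si](C)(C)OS(=O)(=O)C(F)(F)F
Why: Silylation of a hindered secondary alcohol with the silyl triflate and a non-nucleophilic base; this also blocks retro-aldol cleavage in the next step.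

Step 6
Reactants: 10 (S)-4-benzyl-3-[(2S,3R,4R)-3,5-bis[(tert-butyldimethylsilyl)oxy]-2-ethyl-4-methylpentanoyl]-1,3-oxazolidin-2-one
Product: 11 (2R,3R,4R)-3,5-bis[(tert-butyldimethylsilyl)oxy]-2-ethyl-4-methylpentan-1-ol
Conditions: LiBH4, H2O (1 equiv), Et2O, 0 °C → rt
Reagents that add atoms: none
Why: Reductive cleavage of the N-acyl oxazolidinone at the exocyclic carbonyl by LiBH4, which should proceed without epimerisation and return the auxiliary.

Step 7
Reactants: 12 2-bromobutanoyl bromide (racemic); 13 2-(trimethylsilyl)ethanol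
Product: 14 2-(trimethylsilyl)ethyl 2-bromobutanoate (racemic)
Conditions: pyridine, CH2Cl2, 0 °C → rt
Reagents that add atoms: none
Why: Acylation of the alcohol by the acid bromide (ester formation); the stereocentre is racemic and is erased in the next step.

Step 8
Reactants: 14 2-(trimethylsilyl)ethyl 2-bromobutanoate (racemic); 15 triphenylphosphine
Product: 17 2-(trimethylsilyl)ethyl 2-(triphenylphosphoranylidene)butanoate, via phosphonium bromide 16 (not isolated)
Conditions: PhMe, 90 °C; then CH2Cl2, 1 M aq. NaOH, 0 °C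
Reagents that add atoms: none
Why: SN2 quaternisation of PPh3 by the α-bromo ester, then deprotonation of the acidic α-CH to the ester-stabilised ylide (standard Wittig reagent synthesis).

Step 9
Reactants: 11 (2R,3R,4R)-3,5-bis[(tert-butyldimethylsilyl)oxy]-2-ethyl-4-methylpentan-1-ol; 17 2-(trimethylsilyl)ethyl 2-(triphenylphosphoranylidene)butanoate
Product: 19 2-(trimethylsilyl)ethyl (2E,4R,5S,6R)-5,7-bis[(tert-butyldimethylsilyl)oxy]-2,4-diethyl-6-methylhept-2-enoate, via aldehyde 18 (not isolated)
Conditions: Dess–Martin periodinane (1.3 equiv), 17 (2.5 equiv), CH2Cl2, 0 °C → rt, then 40 °C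
Reagents that add atoms: none
Why: Dess–Martin oxidation in the presence of the stabilised ylide (tandem oxidation–Wittig) traps the epimerisable α-branched aldehyde as it forms, and the α-substituted ester ylide should give the (E)-trisubstituted enoate (ester trans to the chain); no stereocentre is touched.

Step 10
Reactants: 19 2-(trimethylsilyl)ethyl (2E,4R,5S,6R)-5,7-bis[(tert-butyldimethylsilyl)oxy]-2,4-diethyl-6-methylhept-2-enoate
Product: 20 2-(trimethylsilyl)ethyl (2E,4R,5S,6R)-5-[(tert-butyldimethylsilyl)oxy]-2,4-diethyl-7-hydroxy-6-methylhept-2-enoate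
Conditions: camphorsulfonic acid (0.2 equiv), MeOH/CH2Cl2 1:1, 0 °C
Reagents that add atoms: none
Why: Acid-catalysed methanolysis removes the unhindered primary TBS ether much faster than the secondary one flanked by two branched carbons (selective desilylation); the silylethyl ester is inert here.

Step 11
Reactants: 21 propyltriphenylphosphonium bromide; 22 ethyl formate
Product: 24 2-(triphenylphosphoranylidene)butanal, via propylidenetriphenylphosphorane 23 (not isolated)
Conditions: KOt-Bu (2 equiv), THF, 0 °C; then 22, 0 °C → rt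
Reagents that add atoms: none
Why: C-Formylation of the non-stabilised ylide by ethyl formate, followed by loss of the now acidic α-proton, gives the formyl-stabilised ylide (acylation of a phosphorus ylide).

Step 12
Reactants: 20 2-(trimethylsilyl)ethyl (2E,4R,5S,6R)-5-[(tert-butyldimethylsilyl)oxy]-2,4-diethyl-7-hydroxy-6-methylhept-2-enoate; 24 2-(triphenylphosphoranylidene)butanal
Product: 26 2-(trimethylsilyl)ethyl (2E,4R,5R,6R,7E)-5-[(tert-butyldimethylsilyl)oxy]-2,4,8-triethyl-6-methyl-9-oxonona-2,7-dienoate, via aldehyde 25 (not isolated)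
Conditions: Dess–Martin periodinane, CH2Cl2, 0 °C → rt; aqueous wash, solvent exchange without chromatography; then 24 (1.3 equiv), PhMe, 80 °C
Reagents that add atoms: none
Why: Dess–Martin oxidation gives the α-methyl aldehyde, used unpurified to protect C1, and the Wittig reaction with the formyl-stabilised ylide should give the (E)-enal (chain trans to CHO); the saturated aldehyde reacts much faster than the product enal, which limits double homologation.

Step 13
Reactants: 26 2-(trimethylsilyl)ethyl (2E,4R,5R,6R,7E)-5-[(tert-butyldimethylsilyl)oxy]-2,4,8-triethyl-6-methyl-9-oxonona-2,7-dienoate; 24 2-(triphenylphosphoranylidene)butanal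
Product: 27 2-(trimethylsilyl)ethyl (2E,4R,5R,6R,7E,9E)-5-[(tert-butyldimethylsilyl)oxy]-2,4,8,10-tetraethyl-6-methyl-11-oxoundeca-2,7,9-trienoate
Conditions: 24 (3 equiv), PhMe, 100 °C
Reagents that add atoms: none
Why: A second Wittig reaction of the same formyl-stabilised ylide with the α-branched enal should again give the (E)-alkene; the acceptor-substituted diene so formed is a poor partner for the tethered enoate, so no premature cycloaddition is expected at this temperature.

Step 14
Reactants: 27 2-(trimethylsilyl)ethyl (2E,4R,5R,6R,7E,9E)-5-[(tert-butyldimethylsilyl)oxy]-2,4,8,10-tetraethyl-6-methyl-11-oxoundeca-2,7,9-trienoate; 28 diethyl benzylphosphonate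
Product: 30 2-(trimethylsilyl)ethyl (2E,4R,5R,6R,7E,9E,11E)-5-[(tert-butyldimethylsilyl)oxy]-2,4,8,10-tetraethyl-6-methyl-12-phenyldodeca-2,7,9,11-tetraenoate, via sodium phosphonate carbanion 29 (not isolated)
Conditions: 28, NaN(SiMe3)2, THF, −78 °C; then 27, −78 → 0 °C; product kept cold
Reagents that add atoms: none
Why: Horner–Wadsworth–Emmons olefination with the benzylphosphonate anion should give the (E)-styryl double bond; adding the aldehyde to the preformed anion at −78 °C favours carbonyl attack over deprotonation of the dienal or the enoate.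

Step 15
Reactants: 30 2-(trimethylsilyl)ethyl (2E,4R,5R,6R,7E,9E,11E)-5-[(tert-butyldimethylsilyl)oxy]-2,4,8,10-tetraethyl-6-methyl-12-phenyldodeca-2,7,9,11-tetraenoate
Product: 31 2-(trimethylsilyl)ethyl (1R,2R,3R,3aS,4S,5R,7aS)-2-[(tert-butyldimethylsilyl)oxy]-3,4,5,7-tetraethyl-1-methyl-5-[(E)-2-phenylethenyl]-2,3,3a,4,5,7a-hexahydro-1H-indene-4-carboxylate
Conditions: PhMe (0.01 M), 2,6-di-tert-butyl-4-methylphenol (cat.), 110 °C, sealed tube, Ar
Reagents that add atoms: none
Why: A thermal, concerted, suprafacial [4+2] cycloaddition joins the C5=C6–C7=C7a diene (electron-rich through styryl conjugation) to the C3a=C4 enoate, the closest known reaction type being the type 1 intramolecular Diels–Alder reaction of 1,3,8-nonatrienes that gives trans-fused hydrindenes. Ring A closes through the two new bonds C4–C5 and C3a–C7a of the six-membered transition state, and ring B closes through the same C3a–C7a bond in the fused mode, because the three-atom tether C1–C2–C3 leaves from the diene terminus; this tether also rules out the other diene of the triene (C6=C5–CH=CHPh), which could only give a strained seven-membered ring holding an (E)-alkene. C5 and C4 are set by the alkene geometries, styryl "outside" on the (E)-diene terminus and ester trans to the tether on the (E)-enoate, together with the endo placing of the ester under the diene, which puts CO2R cis to styryl and makes the ring fusion trans. C7a is controlled by C1 and C3a by C3 through allylic 1,3-strain: the C1–H and C3–H bonds eclipse the alkene carbons C7 and C4, each of which carries a cis ethyl group, so the methyl and ethyl substituents turn away and the C2 bridge is presented to one face of each π system. The step needs endo over exo and one of two faces on each partner; the 1,3-anti arrangement of C1 and C3 makes the two facial preferences matched, and both are satisfied only in the ester-endo transition state that leads to (3aS,4S,5R,7aS). The C2 silyl ether keeps C1 and C3 from epimerising at 110 °C, which a C2 ketone flanked by two allylic methines would not.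

Step 16
Reactants: 31 2-(trimethylsilyl)ethyl (1R,2R,3R,3aS,4S,5R,7aS)-2-[(tert-butyldimethylsilyl)oxy]-3,4,5,7-tetraethyl-1-methyl-5-[(E)-2-phenylethenyl]-2,3,3a,4,5,7a-hexahydro-1H-indene-4-carboxylate
Product: 33 (1R,2R,3R,3aS,4S,5R,7aS)-3,4,5,7-tetraethyl-2-hydroxy-1-methyl-5-[(E)-2-phenylethenyl]-2,3,3a,4,5,7a-hexahydro-1H-indene-4-carboxylic acid, via tetrabutylammonium carboxylate 32 (not isolated)
Conditions: Bu4NF (6 equiv), THF, rt → 45 °C; 0.1 M aq. HCl work-up
Reagents that add atoms: none
Why: Fluoride attacks silicon in both groups: the 2-(trimethylsilyl)ethyl ester fragments to ethene, Me3SiF and the carboxylate without any attack at the neopentyl-type acyl carbon, and the hindered secondary TBS ether is then cleaved more slowly (fluoride-mediated desilylation); no stereocentre is affected.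

Step 17
Reactants: 33 (1R,2R,3R,3aS,4S,5R,7aS)-3,4,5,7-tetraethyl-2-hydroxy-1-methyl-5-[(E)-2-phenylethenyl]-2,3,3a,4,5,7a-hexahydro-1H-indene-4-carboxylic acid
Product: 34 (1R,3R,3aS,4S,5R,7aS)-3,4,5,7-tetraethyl-1-methyl-2-oxo-5-[(E)-2-phenylethenyl]-2,3,3a,4,5,7a-hexahydro-1H-indene-4-carboxylic acid
Conditions: Dess–Martin periodinane, CH2Cl2, rt
Reagents that add atoms: none
Why: Dess–Martin oxidation of the secondary alcohol to the ketone under near-neutral conditions that tolerate the free acid and both alkenes; C1 and C3 already have the all-trans arrangement expected to be the thermodynamically preferred one around the cyclopentanone, so they should not drift.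

**Compound list**

1 | methyl (R)-3-hydroxy-2-methylpropanoate | COC(=O)[C@H](C)CO | starting material
2 | methyl (R)-3-[(tert-butyldimethylsilyl)oxy]-2-methylpropanoate | COC(=O)[C@H](C)CO[Si](C)(C)C(C)(C)C | intermediate
3 | (R)-3-[(tert-butyldimethylsilyl)oxy]-2-methylpropanal | O=C[C@H](C)CO[Si](C)(C)C(C)(C)C | intermediate
4 | (S)-4-benzyl-1,3-oxazolidin-2-one | O=C1N[C@@H](Cc2ccccc2)CO1 | starting material
5 | butanoyl chloride | CCCC(=O)Cl | starting material
6 | lithium (S)-4-benzyl-2-oxo-1,3-oxazolidin-3-ide | [Li+].O=C1[N-][C@@H](Cc2ccccc2)CO1 | intermediate (not isolated)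
7 | (S)-4-benzyl-3-butanoyl-1,3-oxazolidin-2-one | CCCC(=O)N1[C@@H](Cc2ccccc2)COC1=O | intermediate
8 | (S)-4-benzyl-3-[(1Z)-1-[(dibutylboranyl)oxy]but-1-en-1-yl]-1,3-oxazolidin-2-one | CC/C=C(\OB(CCCC)CCCC)N1[C@@H](Cc2ccccc2)COC1=O | intermediate (not isolated)
9 | (S)-4-benzyl-3-[(2S,3R,4R)-5-[(tert-butyldimethylsilyl)oxy]-2-ethyl-3-hydroxy-4-methylpentanoyl]-1,3-oxazolidin-2-one | CC(C)(C)[Si](C)(C)OC[C@@H](C)[C@@H](O)[C@H](CC)C(=O)N1[C@@H](Cc2ccccc2)COC1=O | intermediate
10 | (S)-4-benzyl-3-[(2S,3R,4R)-3,5-bis[(tert-butyldimethylsilyl)oxy]-2-ethyl-4-methylpentanoyl]-1,3-oxazolidin-2-one | CC(C)(C)[Si](C)(C)OC[C@@H](C)[C@@H](O[Si](C)(C)C(C)(C)C)[C@H](CC)C(=O)N1[C@@H](Cc2ccccc2)COC1=O | intermediate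
11 | (2R,3R,4R)-3,5-bis[(tert-butyldimethylsilyl)oxy]-2-ethyl-4-methylpentan-1-ol | CC(C)(C)[Si](C)(C)OC[C@@H](C)[C@@H](O[Si](C)(C)C(C)(C)C)[C@H](CC)CO | intermediate
12 | 2-bromobutanoyl bromide (racemic) | CCC(Br)C(=O)Br | starting material
13 | 2-(trimethylsilyl)ethanol | C[Si](C)(C)CCO | starting material
14 | 2-(trimethylsilyl)ethyl 2-bromobutanoate (racemic) | CCC(Br)C(=O)OCC[Si](C)(C)C | intermediate
15 | triphenylphosphine | c1ccc(cc1)P(c1ccccc1)c1ccccc1 | starting material
16 | {1-[2-(trimethylsilyl)ethoxycarbonyl]propyl}triphenylphosphonium bromide (racemic) | CCC(C(=O)OCC[Si](C)(C)C)[P+](c1ccccc1)(c1ccccc1)c1ccccc1.[Br-] | intermediate (not isolated)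
17 | 2-(trimethylsilyl)ethyl 2-(triphenylphosphoranylidene)butanoate | CCC(C(=O)OCC[Si](C)(C)C)=P(c1ccccc1)(c1ccccc1)c1ccccc1 | intermediate
18 | (2S,3R,4R)-3,5-bis[(tert-butyldimethylsilyl)oxy]-2-ethyl-4-methylpentanal | CC(C)(C)[Si](C)(C)OC[C@@H](C)[C@@H](O[Si](C)(C)C(C)(C)C)[C@H](CC)C=O | intermediate (not isolated)
19 | 2-(trimethylsilyl)ethyl (2E,4R,5S,6R)-5,7-bis[(tert-butyldimethylsilyl)oxy]-2,4-diethyl-6-methylhept-2-enoate | CC(C)(C)[Si](C)(C)OC[C@@H](C)[C@@H](O[Si](C)(C)C(C)(C)C)[C@H](CC)/C=C(CC)/C(=O)OCC[Si](C)(C)C | intermediate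
20 | 2-(trimethylsilyl)ethyl (2E,4R,5S,6R)-5-[(tert-butyldimethylsilyl)oxy]-2,4-diethyl-7-hydroxy-6-methylhept-2-enoate | OC[C@@H](C)[C@@H](O[Si](C)(C)C(C)(C)C)[C@H](CC)/C=C(CC)/C(=O)OCC[Si](C)(C)C | intermediate
21 | propyltriphenylphosphonium bromide | CCC[P+](c1ccccc1)(c1ccccc1)c1ccccc1.[Br-] | starting material
22 | ethyl formate | CCOC=O | starting material
23 | propylidenetriphenylphosphorane | CCC=P(c1ccccc1)(c1ccccc1)c1ccccc1 | intermediate (not isolated)
24 | 2-(triphenylphosphoranylidene)butanal | CCC(C=O)=P(c1ccccc1)(c1ccccc1)c1ccccc1 | intermediate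
25 | 2-(trimethylsilyl)ethyl (2E,4R,5S,6S)-5-[(tert-butyldimethylsilyl)oxy]-2,4-diethyl-6-methyl-7-oxohept-2-enoate | O=C[C@@H](C)[C@@H](O[Si](C)(C)C(C)(C)C)[C@H](CC)/C=C(CC)/C(=O)OCC[Si](C)(C)C | intermediate (not isolated)
26 | 2-(trimethylsilyl)ethyl (2E,4R,5R,6R,7E)-5-[(tert-butyldimethylsilyl)oxy]-2,4,8-triethyl-6-methyl-9-oxonona-2,7-dienoate | O=C/C(CC)=C/[C@@H](C)[C@@H](O[Si](C)(C)C(C)(C)C)[C@H](CC)/C=C(CC)/C(=O)OCC[Si](C)(C)C | intermediate
27 | 2-(trimethylsilyl)ethyl (2E,4R,5R,6R,7E,9E)-5-[(tert-butyldimethylsilyl)oxy]-2,4,8,10-tetraethyl-6-methyl-11-oxoundeca-2,7,9-trienoate | O=C/C(CC)=C/C(CC)=C/[C@@H](C)[C@@H](O[Si](C)(C)C(C)(C)C)[C@H](CC)/C=C(CC)/C(=O)OCC[Si](C)(C)C | intermediate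
28 | diethyl benzylphosphonate | CCOP(=O)(Cc1ccccc1)OCC | starting material
29 | sodium (diethoxyphosphoryl)(phenyl)methanide | [Na+].CCOP(=O)([CH-]c1ccccc1)OCC | intermediate (not isolated)
30 | 2-(trimethylsilyl)ethyl (2E,4R,5R,6R,7E,9E,11E)-5-[(tert-butyldimethylsilyl)oxy]-2,4,8,10-tetraethyl-6-methyl-12-phenyldodeca-2,7,9,11-tetraenoate | c1ccccc1/C=C/C(CC)=C/C(CC)=C/[C@@H](C)[C@@H](O[Si](C)(C)C(C)(C)C)[C@H](CC)/C=C(CC)/C(=O)OCC[Si](C)(C)C | intermediate
31 | 2-(trimethylsilyl)ethyl (1R,2R,3R,3aS,4S,5R,7aS)-2-[(tert-butyldimethylsilyl)oxy]-3,4,5,7-tetraethyl-1-methyl-5-[(E)-2-phenylethenyl]-2,3,3a,4,5,7a-hexahydro-1H-indene-4-carboxylate | CCC1=C[C@](/C=C/c2ccccc2)(CC)[C@@](CC)(C(=O)OCC[Si](C)(C)C)[C@H]2[C@H]1[C@@H](C)[C@@H](O[Si](C)(C)C(C)(C)C)[C@@H]2CC | intermediate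
32 | tetrabutylammonium (1R,2R,3R,3aS,4S,5R,7aS)-2-[(tert-butyldimethylsilyl)oxy]-3,4,5,7-tetraethyl-1-methyl-5-[(E)-2-phenylethenyl]-2,3,3a,4,5,7a-hexahydro-1H-indene-4-carboxylate | CCCC[N+](CCCC)(CCCC)CCCC.CCC1=C[C@](/C=C/c2ccccc2)(CC)[C@@](CC)(C(=O)[O-])[C@H]2[C@H]1[C@@H](C)[C@@H](O[Si](C)(C)C(C)(C)C)[C@@H]2CC | intermediate (not isolated)
33 | (1R,2R,3R,3aS,4S,5R,7aS)-3,4,5,7-tetraethyl-2-hydroxy-1-methyl-5-[(E)-2-phenylethenyl]-2,3,3a,4,5,7a-hexahydro-1H-indene-4-carboxylic acid | CCC1=C[C@](/C=C/c2ccccc2)(CC)[C@@](CC)(C(=O)O)[C@H]2[C@H]1[C@@H](C)[C@@H](O)[C@@H]2CC | intermediate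
34 | (1R,3R,3aS,4S,5R,7aS)-3,4,5,7-tetraethyl-1-methyl-2-oxo-5-[(E)-2-phenylethenyl]-2,3,3a,4,5,7a-hexahydro-1H-indene-4-carboxylic acid | CCC1=C[C@](/C=C/c2ccccc2)(CC)[C@@](CC)(C(=O)O)[C@H]2[C@H]1[C@@H](C)C(=O)[C@@H]2CC | target

**Count and risks**

Total step count: 17 (13 in the main line plus reagent preparations in steps 3, 7, 8 and 11).
Longest linear sequence: 13 steps (1, 2, 4, 5, 6, 9, 10, 12, 13, 14, 15, 16, 17).

Steps most likely to fail:

1. Step 15 (cycloaddition). The ester dienophile needs about 110 °C. At that temperature endo/exo or facial selectivity may erode, and a 1,5-hydrogen shift from the "inside" ethyl CH2 into the triene, or polymerisation, may compete. The fallback moves the cycloaddition to the aldehyde oxidation level and sets out from 30. Reduction with i-Bu2AlH (CH2Cl2, −78 °C) should give the allylic alcohol F1. MnO2 (CH2Cl2, rt) should then give the enal F2, whose lower LUMO should allow cyclisation at 40–60 °C in PhMe, or with Me2AlCl at −78 °C, to the aldehyde F3. Oxidation with NaClO2/NaH2PO4/2-methylbut-2-ene in t-BuOH/H2O should give the acid F4. Bu4NF in THF then removes the TBS ether, and the fallback comes back to the route at 33.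

2. Step 13 (second formyl-ylide olefination). The α-branched, conjugated enal is a sluggish electrophile. Long heating with excess ylide may lead to incomplete conversion, a third homologation of the product, or thermal degradation. The fallback sets out from 26 and installs the remaining diene carbons and the phenyl ring in one Horner–Wadsworth–Emmons reaction. Diethyl [(1E)-1-phenylpent-1-en-3-yl]phosphonate F5 is made from commercial diethyl cinnamylphosphonate by α-ethylation (LiN(i-Pr)2, EtI, THF, −78 °C). Its lithium anion (n-BuLi, THF, −78 °C → rt) is added to 26; the anion-stabilising styryl group should end up trans to the aldehyde residue, giving the (E)-C5=C6 bond. The fallback comes back to the route at 30 and bypasses 27.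

3. Step 14 (benzylphosphonate olefination). The strongly basic carbanion may deprotonate the dienal at its ε-position (C1–H) or the enoate at its γ-position (C3–H) instead of adding to the carbonyl. That would erode configuration at C1 or C3 or move double bonds. The fallback is non-basic and sets out from 27. Takai iodo-olefination (CHI3, CrCl2, THF/dioxane, 0 °C → rt) should give the (E)-iodotetraene F6. Suzuki–Miyaura coupling with phenylboronic acid (Pd(PPh3)4, K3PO4, THF/H2O, rt) then installs the phenyl ring with retention of geometry. The fallback comes back to the route at 30.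

**Further compounds**

F1 | step 15 | (2E,4R,5R,6R,7E,9E,11E)-5-[(tert-butyldimethylsilyl)oxy]-2,4,8,10-tetraethyl-6-methyl-12-phenyldodeca-2,7,9,11-tetraen-1-ol | c1ccccc1/C=C/C(CC)=C/C(CC)=C/[C@@H](C)[C@@H](O[Si](C)(C)C(C)(C)C)[C@H](CC)/C=C(CC)/CO
F2 | step 15 | (2E,4R,5R,6R,7E,9E,11E)-5-[(tert-butyldimethylsilyl)oxy]-2,4,8,10-tetraethyl-6-methyl-12-phenyldodeca-2,7,9,11-tetraenal | c1ccccc1/C=C/C(CC)=C/C(CC)=C/[C@@H](C)[C@@H](O[Si](C)(C)C(C)(C)C)[C@H](CC)/C=C(CC)/C=O
F3 | step 15 | (1R,2R,3R,3aS,4S,5R,7aS)-2-[(tert-butyldimethylsilyl)oxy]-3,4,5,7-tetraethyl-1-methyl-5-[(E)-2-phenylethenyl]-2,3,3a,4,5,7a-hexahydro-1H-indene-4-carbaldehyde | CCC1=C[C@](/C=C/c2ccccc2)(CC)[C@@](CC)(C=O)[C@H]2[C@H]1[C@@H](C)[C@@H](O[Si](C)(C)C(C)(C)C)[C@@H]2CC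
F4 | step 15 | (1R,2R,3R,3aS,4S,5R,7aS)-2-[(tert-butyldimethylsilyl)oxy]-3,4,5,7-tetraethyl-1-methyl-5-[(E)-2-phenylethenyl]-2,3,3a,4,5,7a-hexahydro-1H-indene-4-carboxylic acid | CCC1=C[C@](/C=C/c2ccccc2)(CC)[C@@](CC)(C(=O)O)[C@H]2[C@H]1[C@@H](C)[C@@H](O[Si](C)(C)C(C)(C)C)[C@@H]2CC
F5 | step 13 | diethyl [(1E)-1-phenylpent-1-en-3-yl]phosphonate (racemic) | CCC(/C=C/c1ccccc1)P(=O)(OCC)OCC
F6 | step 14 | 2-(trimethylsilyl)ethyl (2E,4R,5R,6R,7E,9E,11E)-5-[(tert-butyldimethylsilyl)oxy]-2,4,8,10-tetraethyl-12-iodo-6-methyldodeca-2,7,9,11-tetraenoate | I/C=C/C(CC)=C/C(CC)=C/[C@@H](C)[C@@H](O[Si](C)(C)C(C)(C)C)[C@H](CC)/C=C(CC)/C(=O)OCC[Si](C)(C)C
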